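(All runs were computed for an exercise, noise included.)

I decided to carry one number from the two earlier runs instead of a rate, because both had stopped while starting material was still there, 59 % in ash and 68 % in oak.

in all of them: initiator 0.75 mol%

| charge | starting material | reagent | transfer agent | scavenger | remark | time |
|---|---|---|---|---|---|---|
| ash | 0.094 M | 1.1 equiv | 9.4 mM | 0.50 equiv | the very flask that is asked about, followed so far |  |
| oak | 0.063 M | 1.1 equiv | 9.4 mM | 0.50 equiv | run made earlier |  |
| flask | 0.094 M | 1.10 equiv | 9.40 mM | 0.500 equiv |  | 8.0 d |

- ash (time / h: starting material / %, target / %): 3.00: 75, 25; 6.00: 63, 34; 15.0: 57, 40; 30.0: 59, 44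
- oak (time / d: starting material / %, target / %): 0.625: 72, 27; 2.08: 68, 30; 4.00: 69, 31; 6.00: 68, 30

(scatter of a reading: 1.5 percentage points)

* part of the starting material that has reacted at 8.0 d
* share of free reagent in free reagent and idle adduct together, at 8.0 d

- the earlier runs do not show how much of reagent is bound; that part of a forecast is a guess

Ash and oak look nearly the same: they have the same equivalents, the same initiator loading and the same molarity of transfer agent, and they differ in dilution. Ash was flat by 15.0 h and oak by 2.08 d, so I read both as chains that had stopped by those readings. They ended apart, I judged, because the logarithm of charged over left stood at 1.46 between ash and oak, close to the ratio of their charges, 1.49.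

So I defined s, the stall constant, as that logarithm at the plateau per molar of starting material charged, and read 6.12 M⁻¹ from oak. Ash's readings gave 5.98 M⁻¹ at 15.0 h and 5.61 M⁻¹ at 30.0 h. For ash at 8.0 d, s gave me 43.8 % reacted.

The forecast said 45 % reacted and 45 % free, the latter a guess: “Binding strength is unknown”.

    reagent ⇌ dormant form (K = 1.20, k = 9.58 × 10⁻⁵ s⁻¹)
    starting material + second chain carrier → released group + first chain carrier (k = 1.86 × 10⁵ M⁻¹ s⁻¹)
    reagent + released group ⇌ idle adduct, settled at all times (K = 3.12 M⁻¹)
    transfer agent + first chain carrier → side product + idle radical (kL = 32400 M⁻¹ s⁻¹)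
    starting material + initiating radical → capped initiator + first chain carrier (k = 5.00 × 10⁵ M⁻¹ s⁻¹)
    scavenger + released group → scavenged by-product (k = 0.0134 M⁻¹ s⁻¹)
    2 first chain carrier → ended chains A (k = 6.00 × 10⁸ M⁻¹ s⁻¹)
    initiator → 2 initiating radical (k = 5.63 × 10⁻⁵ s⁻¹)
    reagent + first chain carrier → target + second chain carrier (k = 1.70 × 10⁵ M⁻¹ s⁻¹)
    2 idle radical → ended radicals (k = 3.00 × 10⁷ M⁻¹ s⁻¹)
    2 second chain carrier → ended chains B (k = 1.50 × 10⁹ M⁻¹ s⁻¹)

Ash gave 43.1 % reacted, which returns 6.00 M⁻¹ for s. The free share was 100 %, 55 percentage points above the forecast, with idle adduct at 0 M and dormant form at 0.0351 M. For the more dilute neighbour flask, with 0.024 M of starting material and the equivalents and loadings of the recipe held, s gives 13.7 %, and that flask gave 13.8 %. Ash had come to rest: initiator, the first charge to run out, stood at 0 % of its charge at 8.00 d, and starting material stood at 56.9 % then and 56.9 % at 80.0 d. At 80.0 d the reacted part stood at 43.1 %.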